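Everything rests on cutting C3–C4 of pyranone ring C while O1–C2 stays in place. The flavanone is read as the hydroacylation isomer of an achiral 2-(1-arylvinyloxy)benzaldehyde. The feature exploited is the array O1–C2(H)(aryl)–C3H2–C4(=O) on ring A. One enantioselective rhodium-catalysed 6-endo alkene hydroacylation carries the formyl hydrogen to C2, joins acyl carbon C4 to C3, closes ring C and sets the only stereocentre (2R). No base is present, so the retro-oxa-Michael lability of C2 is never provoked. The precursor is an α-aryloxystyrene that already holds the complete prenylated chromene ring B. It comes from methylenation of an aryl ester and formylation of ring A.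

Key step: step 8

Assumption: the sense of induction cannot be read from the structure. (R)-DTBM-SEGPHOS is written as the antipode that delivers hydride to the Si face of C2. The commercial (S)-antipode takes its place if the sense proves opposite.

Step 1
Reactants: 1 methyl 4-hydroxy-3,5-diiodobenzoate; 2 tributyl(3-methylbut-2-en-1-yl)stannane (2.4 equiv)
Product: 3 methyl 4-hydroxy-3,5-bis(3-methylbut-2-en-1-yl)benzoate
Conditions: Pd(PPh3)4 (5 mol %), DMF, 90 °C
Reagents that add atoms: none
Why: Twofold Stille coupling, in which both C–I bonds add readily to Pd(0) and reductive elimination from the η3-prenyl(aryl)palladium places the arene on the unsubstituted allyl terminus, so that linear prenyl groups should result.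

Step 2
Reactants: 3 methyl 4-hydroxy-3,5-bis(3-methylbut-2-en-1-yl)benzoate
Product: 5 methyl 2,2-dimethyl-8-(3-methylbut-2-en-1-yl)-2H-chromene-6-carboxylate, via o-quinone methide 4 (not isolated)
Conditions: DDQ (1.1 equiv), PhMe, 80 °C
Reagents that add atoms: none
Why: DDQ dehydrogenation of an o-prenylphenol gives o-quinone methide 4 by hydride abstraction from the benzylic-allylic CH2, 4 closes by oxa-6π electrocyclisation, and since the two prenyl groups are equivalent and the single OH is consumed by the first closure, the reaction should stop at one chromene.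

Step 3
Reactants: 5 methyl 2,2-dimethyl-8-(3-methylbut-2-en-1-yl)-2H-chromene-6-carboxylate
Product: 6 2,2-dimethyl-8-(3-methylbut-2-en-1-yl)-2H-chromene-6-carboxylic acid
Conditions: LiOH, THF/MeOH/H2O, 50 °C; then 1 M HCl to pH 3
Reagents that add atoms: lithium hydroxide, [Li+].[OH-]
Why: Saponification of an unhindered aryl methyl ester, to which the prenyl and chromene alkenes and the aryl ether are inert.

Step 4
Reactants: 7 4-bromobenzene-1,3-diol (4-bromoresorcinol)
Product: 8 2-bromo-5-(triisopropylsilyloxy)phenol
Conditions: TIPSCl (1.0 equiv), imidazole, CH2Cl2, −20 to 0 °C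
Reagents that add atoms: triisopropylsilyl chloride, CC(C)[Si](Cl)(C(C)C)C(C)C
Why: Sterically controlled monosilylation, in which the bulky silyl chloride should take the open hydroxyl para to bromine faster than the hydroxyl flanked by bromine.

Step 5
Reactants: 6 2,2-dimethyl-8-(3-methylbut-2-en-1-yl)-2H-chromene-6-carboxylic acid; 8 2-bromo-5-(triisopropylsilyloxy)phenol
Product: 9 2-bromo-5-(triisopropylsilyloxy)phenyl 2,2-dimethyl-8-(3-methylbut-2-en-1-yl)-2H-chromene-6-carboxylate
Conditions: DCC, DMAP (cat.), CH2Cl2, 0 °C to rt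
Reagents that add atoms: none
Why: Steglich esterification, in which DMAP passes the O-acylisourea on as an acylpyridinium ion that acylates even the hindered o-bromophenol, and which installs the future O1–C2 bond.

Step 6
Reactants: 9 2-bromo-5-(triisopropylsilyloxy)phenyl 2,2-dimethyl-8-(3-methylbut-2-en-1-yl)-2H-chromene-6-carboxylate
Product: 10 6-{1-[2-bromo-5-(triisopropylsilyloxy)phenoxy]ethenyl}-2,2-dimethyl-8-(3-methylbut-2-en-1-yl)-2H-chromene
Conditions: Cp2TiMe2 (2.5 equiv), PhMe, 70 °C, dark; filtration through basic alumina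
Reagents that add atoms: dimethyltitanocene (Petasis reagent), C[Ti](C)(C1C=CC=C1)C1C=CC=C1
Why: Petasis methylenation, in which the thermally formed titanium methylidene adds [2+2] to the ester C=O and cycloreverts to the enol ether, a non-acidic reaction type that is standard for aryl benzoates and leaves the aryl bromide, the silyl ether and the tri- and cis-disubstituted alkenes alone.

Step 7
Reactants: 10 6-{1-[2-bromo-5-(triisopropylsilyloxy)phenoxy]ethenyl}-2,2-dimethyl-8-(3-methylbut-2-en-1-yl)-2H-chromene
Product: 13 2-({1-[2,2-dimethyl-8-(3-methylbut-2-en-1-yl)-2H-chromen-6-yl]ethenyl}oxy)-4-(triisopropylsilyloxy)benzaldehyde, via aryllithium 11 (not isolated), via lithium hemiaminal alkoxide 12 (not isolated)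
Conditions: n-BuLi, THF, −78 °C; DMF, −78 to 0 °C; then H2O
Reagents that add atoms: N,N-dimethylformamide, CN(C)C=O
Why: Bromine–lithium exchange outruns any addition to the styrene-type enol ether at −78 °C, and aryllithium 11 is formylated by DMF (Bouveault-type formylation) through the stable alkoxide 12, which collapses to the aldehyde only on a non-acidic quench that the enol ether tolerates.

Step 8
Reactants: 13 2-({1-[2,2-dimethyl-8-(3-methylbut-2-en-1-yl)-2H-chromen-6-yl]ethenyl}oxy)-4-(triisopropylsilyloxy)benzaldehyde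
Product: 14 (2R)-2-[2,2-dimethyl-8-(3-methylbut-2-en-1-yl)-2H-chromen-6-yl]-7-(triisopropylsilyloxy)-2,3-dihydro-4H-chromen-4-one
Conditions: [Rh(cod)Cl]2 (2.5 mol %), (R)-DTBM-SEGPHOS (5 mol %), NaBArF4 (5 mol %), 4 Å MS, 1,4-dioxane, 80 °C
Reagents that add atoms: none
Why: Proposed new method: the cationic Rh(I)–bisphosphine inserts into the formyl C–H bond of 13, the tethered C2=C3 enol ether binds to the acyl rhodium(III) hydride, the hydride migrates to C2 to leave a primary C3–Rh bond in a seven-membered acyl rhodacycle, and C–C reductive elimination joins C3 to C4. The closest known reaction type is the endo-selective enantioselective intramolecular hydroacylation of ortho-(2-substituted allyl)benzaldehydes to 3-substituted tetralones, of which 13 is the 1-oxa analogue, together with the hydroacylation of N-(1-arylvinyl) heteroaryl carbaldehydes, which shows that a heteroatom-bearing 1,1-disubstituted alkene inserts in the same sense; an aryl enol ether in a six-ring closure has not been shown. Ring C closes in the 6-endo-trig mode, because the 5-exo alternative needs a tertiary benzylic C2–Rh bond and a reductive elimination that builds a quaternary carbon, and because the polarity of the enol ether (C2 δ+, C3 δ−) directs the hydride to C2. C2 is the only new stereocentre and is controlled by the ligand, whose aryl quadrants let the chelated alkene bind through one enantiotopic face, and hydride delivery to the Si face of C2 gives (2R). The step needs chemoselectivity among three alkenes, secured by the chelate that only C2=C3 can form with the acyl rhodium centre (the prenyl and chromene alkenes are remote, more substituted and would have to react intermolecularly), and the lack of allylic hydrogens on C2=C3 rules out alkene isomerisation. The medium is neutral and aprotic, so that neither hydrolysis of the enol ether nor retro-oxa-Michael opening of 14 should interfere.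

Step 9
Reactants: 14 (2R)-2-[2,2-dimethyl-8-(3-methylbut-2-en-1-yl)-2H-chromen-6-yl]-7-(triisopropylsilyloxy)-2,3-dihydro-4H-chromen-4-one
Product: 15 ent-abyssinone III, (2R)-7-hydroxy-2-[2,2-dimethyl-8-(3-methylbut-2-en-1-yl)-2H-chromen-6-yl]-2,3-dihydro-4H-chromen-4-one
Conditions: TBAF/AcOH (1:1), THF, 0 °C
Reagents that add atoms: none
Why: Fluoride cleavage of a phenolic silyl ether, in which acetic acid buffers the fluoride and protonates the phenoxide at once, so that C3 is not deprotonated and the ring-opening path that would scramble C2 stays closed.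

Compound list
1 | methyl 4-hydroxy-3,5-diiodobenzoate | COC(=O)c1cc(I)c(O)c(I)c1 | starting material
2 | tributyl(3-methylbut-2-en-1-yl)stannane | CCCC[Sn](CCCC)(CCCC)CC=C(C)C | starting material
3 | methyl 4-hydroxy-3,5-bis(3-methylbut-2-en-1-yl)benzoate | COC(=O)c1cc(CC=C(C)C)c(O)c(CC=C(C)C)c1 | intermediate
4 | (Z)-o-quinone methide, methyl 3-(3-methylbut-2-en-1-ylidene)-5-(3-methylbut-2-en-1-yl)-4-oxocyclohexa-1,5-diene-1-carboxylate | O=C1C(CC=C(C)C)=CC(C(=O)OC)=C/C1=C/C=C(C)C | intermediate
5 | methyl 2,2-dimethyl-8-(3-methylbut-2-en-1-yl)-2H-chromene-6-carboxylate | COC(=O)c1cc(CC=C(C)C)c2OC(C)(C)C=Cc2c1 | intermediate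
6 | 2,2-dimethyl-8-(3-methylbut-2-en-1-yl)-2H-chromene-6-carboxylic acid | OC(=O)c1cc(CC=C(C)C)c2OC(C)(C)C=Cc2c1 | intermediate
7 | 4-bromobenzene-1,3-diol | Oc1ccc(Br)c(O)c1 | starting material
8 | 2-bromo-5-(triisopropylsilyloxy)phenol | Oc1cc(O[Si](C(C)C)(C(C)C)C(C)C)ccc1Br | intermediate
9 | 2-bromo-5-(triisopropylsilyloxy)phenyl 2,2-dimethyl-8-(3-methylbut-2-en-1-yl)-2H-chromene-6-carboxylate | O=C(Oc1cc(O[Si](C(C)C)(C(C)C)C(C)C)ccc1Br)c1cc(CC=C(C)C)c2OC(C)(C)C=Cc2c1 | intermediate
10 | 6-{1-[2-bromo-5-(triisopropylsilyloxy)phenoxy]ethenyl}-2,2-dimethyl-8-(3-methylbut-2-en-1-yl)-2H-chromene | C=C(Oc1cc(O[Si](C(C)C)(C(C)C)C(C)C)ccc1Br)c1cc(CC=C(C)C)c2OC(C)(C)C=Cc2c1 | intermediate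
11 | aryllithium from 10 (Li in place of Br) | [Li]c1ccc(O[Si](C(C)C)(C(C)C)C(C)C)cc1OC(=C)c1cc(CC=C(C)C)c2OC(C)(C)C=Cc2c1 | intermediate
12 | lithium hemiaminal alkoxide (adduct of 11 to DMF, carbinol carbon unassigned) | [Li+].[O-]C(N(C)C)c1ccc(O[Si](C(C)C)(C(C)C)C(C)C)cc1OC(=C)c1cc(CC=C(C)C)c2OC(C)(C)C=Cc2c1 | intermediate
13 | 2-({1-[2,2-dimethyl-8-(3-methylbut-2-en-1-yl)-2H-chromen-6-yl]ethenyl}oxy)-4-(triisopropylsilyloxy)benzaldehyde | O=Cc1ccc(O[Si](C(C)C)(C(C)C)C(C)C)cc1OC(=C)c1cc(CC=C(C)C)c2OC(C)(C)C=Cc2c1 | intermediate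
14 | (2R)-2-[2,2-dimethyl-8-(3-methylbut-2-en-1-yl)-2H-chromen-6-yl]-7-(triisopropylsilyloxy)-2,3-dihydro-4H-chromen-4-one | CC(C)=CCc1cc([C@H]2CC(=O)c3ccc(O[Si](C(C)C)(C(C)C)C(C)C)cc3O2)cc2c1OC(C)(C)C=C2 | intermediate
15 | ent-abyssinone III, (2R) | CC(C)=CCc1cc([C@H]2CC(=O)c3ccc(O)cc3O2)cc2c1OC(C)(C)C=C2 | target

Total step count: 9. Longest linear sequence: 8 (steps 1, 2, 3, 5, 6, 7, 8, 9).

Steps most likely to fail

1. Step 8. Possible failure modes:
   - decarbonylation of the acyl rhodium hydride
   - hydride insertion in the 5-exo sense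
   - β-aryloxide elimination from the alkyl rhodium
   - Lewis-acid-induced Prins-type closure of the enol ether onto the aldehyde
   - poor facial selectivity

   The fallback sets out from 6 and comes back at 14. It builds ring C at the flavone level and sets C2 by conjugate hydride delivery, all with known chemistry. Commercial 2,4-dihydroxyacetophenone F1 is silylated at its non-chelated 4-OH (TIPSCl, imidazole) to 2-hydroxy-4-(triisopropylsilyloxy)acetophenone F2. Steglich esterification of F2 with 6 gives the aryl ester F3. Baker–Venkataraman rearrangement (LiHMDS, THF, acetic acid quench) gives the 1,3-diketone F4. Cyclodehydration (cat. TsOH, warm toluene) gives the 7-silyloxyflavone F5. An enantioselective copper hydride 1,4-reduction then delivers 14. Its conditions are Cu(OAc)2, a chiral bisphosphine of the SEGPHOS class, (EtO)2MeSiH and t-BuOH, and this reaction type is established for 2-substituted chromones.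

2. Step 6. Possible failure modes:
   - incomplete methylenation of the hindered, electron-rich aroyl ester
   - engagement of the titanium carbene by the other alkenes
   - hydrolysis of the enol ether during isolation

   The fallback sets out from 6 (with 8 as partner) and comes back at 10. It makes the O1–C2 bond by C–O cross-coupling instead of carbonyl methylenation. Acid 6 with two equivalents of MeLi gives 6-acetyl-2,2-dimethyl-8-(3-methylbut-2-en-1-yl)-2H-chromene F6. Hydrazine converts F6 into the hydrazone F7. Iodine and tetramethylguanidine give the 1-iodovinyl arene F8 (Barton vinyl iodide synthesis). Ullmann-type vinylation of phenol 8 with F8 (CuI, N,N-dimethylglycine, Cs2CO3, dioxane) gives 10. The vinyl iodide should react ahead of the aryl bromide.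

3. Step 9. The risk is erosion of the configuration at C2 by base-induced ring opening and reclosure during the fluoride treatment. The fallback sets out from 13 and comes back at 15. It removes the silyl group before the stereocentre exists. Buffered TBAF on 13 gives 4-hydroxy-2-({1-[2,2-dimethyl-8-(3-methylbut-2-en-1-yl)-2H-chromen-6-yl]ethenyl}oxy)benzaldehyde F9. F9 is then submitted to the hydroacylation conditions of step 8, so that 15 is formed in the last operation under neutral conditions.

Further compounds
F1 | step 8 | 2,4-dihydroxyacetophenone (commercial) | CC(=O)c1ccc(O)cc1O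
F2 | step 8 | 2-hydroxy-4-(triisopropylsilyloxy)acetophenone | CC(=O)c1ccc(O[Si](C(C)C)(C(C)C)C(C)C)cc1O
F3 | step 8 | 2-acetyl-5-(triisopropylsilyloxy)phenyl 2,2-dimethyl-8-(3-methylbut-2-en-1-yl)-2H-chromene-6-carboxylate | CC(=O)c1ccc(O[Si](C(C)C)(C(C)C)C(C)C)cc1OC(=O)c1cc(CC=C(C)C)c2OC(C)(C)C=Cc2c1
F4 | step 8 | 1-[2,2-dimethyl-8-(3-methylbut-2-en-1-yl)-2H-chromen-6-yl]-3-[2-hydroxy-4-(triisopropylsilyloxy)phenyl]propane-1,3-dione | O=C(CC(=O)c1cc(CC=C(C)C)c2OC(C)(C)C=Cc2c1)c1ccc(O[Si](C(C)C)(C(C)C)C(C)C)cc1O
F5 | step 8 | 2-[2,2-dimethyl-8-(3-methylbut-2-en-1-yl)-2H-chromen-6-yl]-7-(triisopropylsilyloxy)-4H-chromen-4-one | O=c1cc(-c2cc(CC=C(C)C)c3OC(C)(C)C=Cc3c2)oc2cc(O[Si](C(C)C)(C(C)C)C(C)C)ccc12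
F6 | step 6 | 6-acetyl-2,2-dimethyl-8-(3-methylbut-2-en-1-yl)-2H-chromene | CC(=O)c1cc(CC=C(C)C)c2OC(C)(C)C=Cc2c1
F7 | step 6 | (E)-hydrazone of F6 | C/C(=N\N)c1cc(CC=C(C)C)c2OC(C)(C)C=Cc2c1
F8 | step 6 | 6-(1-iodoethenyl)-2,2-dimethyl-8-(3-methylbut-2-en-1-yl)-2H-chromene | C=C(I)c1cc(CC=C(C)C)c2OC(C)(C)C=Cc2c1
F9 | step 9 | 4-hydroxy-2-({1-[2,2-dimethyl-8-(3-methylbut-2-en-1-yl)-2H-chromen-6-yl]ethenyl}oxy)benzaldehyde | C=C(Oc1cc(O)ccc1C=O)c1cc(CC=C(C)C)c2OC(C)(C)C=Cc2c1
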